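Numbering of the target: tricyclo[5.4.0.0(2,8)]undecane, with the C9 ketone, C3 and C5 as ester carbons, C6 as the quaternary carbon carrying CH2OH, and methyls on C2, C6 and C11.
Retrosynthesis: remove both angelates; take the C3/C5 diol back to the 3,5-dione; excise C4 (cycloheptane-1,3-dione to cyclohexane-1,2-dione); cut C6–C7 and C2–C8 together to reach the monocyclic 2-bromocyclohex-2-enone 17 with a 3,4-dioxohexanoate chain; cut C1–C2 last (Carroll rearrangement).
Enabling feature: C8 and C7 are the α- and β-carbons of the C9 ketone of the six-membered ring, and C2 and C6 are the two α-carbons of the C3/C5 dicarbonyl unit of the seven-membered ring; a 2-bromo-enone is therefore a C7/C8 bis-electrophile for a bis-enolisable 1,2-dione tethered at C1.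
Forward: ring A (cyclohexenone) first; then in one operation the dione ring (C6–C7) and the cyclobutane (C2–C8); then one-carbon ring expansion to the cycloheptane, reductions and acylation.
Stereochemistry: C11 from an asymmetric deprotonation; C1 by suprafacial [3,3] transfer; C2, C7 and C8 from the ring constraints of the key step; C6 from a face-selective hydroxymethylation; C5 and C3 from two hydroxyl-directed hydride deliveries.

Key step: step 10

Remark: the (S,S)-lithium amide is assumed to give the (R)-enol silane 2; if the sense is opposite, its enantiomer is used.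
Remark: the side-chain stereocentres of 6 to 20 that are drawn without configuration are epimer mixtures; they converge in steps 9 to 12.

Step 1
Reactants: 1 4-methylcyclohexanone
Product: 2 (R)-trimethyl[(4-methylcyclohex-1-en-1-yl)oxy]silane
Conditions: LiN[(S)-CH(Me)Ph]2 (from the amine and n-BuLi), Me3SiCl, THF, −78 °C
Reagents that add atoms: chlorotrimethylsilane C[Si](C)(C)Cl
Why: enantioselective deprotonation of the prochiral ketone by the C2-symmetric lithium amide with in situ silylation should set the methyl-bearing centre (C11 of the target).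

Step 2
Reactants: 2 (R)-trimethyl[(4-methylcyclohex-1-en-1-yl)oxy]silane
Product: 3 (R)-4-methylcyclohex-2-en-1-one
Conditions: Pd(OAc)2, MeCN, rt
Reagents that add atoms: none
Why: Saegusa–Ito oxidation of the regiodefined enol silane should give the enone without touching the stereocentre.

Step 3
Reactants: 3 (R)-4-methylcyclohex-2-en-1-one
Product: 4 (1R,4R)-4-methylcyclohex-2-en-1-ol
Conditions: NaBH4, CeCl3·7H2O, MeOH, −78 °C
Reagents that add atoms: none
Why: Luche 1,2-reduction with axial hydride delivery should give the pseudo-equatorial, trans allylic alcohol.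

Step 4
Reactants: 4 (1R,4R)-4-methylcyclohex-2-en-1-ol; 5 methyl 2-methyl-3-oxobutanoate
Product: 8 3-[(1S,6R)-6-methylcyclohex-2-en-1-yl]butan-2-one, via allyl keto ester 6 (not isolated), via keto acid 7 (not isolated)
Conditions: DMAP (cat.), xylene, 140 °C (−MeOH); then sealed tube, 190 °C
Reagents that add atoms: none
Why: transesterification followed by Carroll rearrangement ([3,3], suprafacial) and decarboxylation should place the new C–C bond on the face of the departing oxygen, trans to the ring methyl (C1 of the target).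

Step 5
Reactants: 8 3-[(1S,6R)-6-methylcyclohex-2-en-1-yl]butan-2-one; 9 ethyl (2S)-2-{[(trifluoromethyl)sulfonyl]oxy}propanoate
Product: 10 ethyl 2-methyl-5-[(1S,6R)-6-methylcyclohex-2-en-1-yl]-4-oxohexanoate
Conditions: LiN(iPr)2, THF, −78 °C; then 9, −78 → −40 °C
Reagents that add atoms: none
Why: the kinetic methyl-ketone enolate should displace the secondary triflate (SN2 enolate alkylation), adding the propanoate arm whose ester later acidifies C6.

Step 6
Reactants: 10 ethyl 2-methyl-5-[(1S,6R)-6-methylcyclohex-2-en-1-yl]-4-oxohexanoate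
Product: 12 ethyl 2-methyl-5-[(1S,6R)-6-methylcyclohex-2-en-1-yl]-4-oxo-3-[(triethylsilyl)oxy]hexanoate, via hydroxy ketone 11 (not isolated)
Conditions: KN(SiMe3)2, THF, −78 °C; 2-(phenylsulfonyl)-3-phenyloxaziridine; then Et3SiCl, −78 → 0 °C
Reagents that add atoms: 2-(phenylsulfonyl)-3-phenyloxaziridine O=S(=O)(c1ccccc1)N1OC1c1ccccc1; chlorotriethylsilane CC[Si](Cl)(CC)CC
Why: kinetic enolisation at the ketone methylene (not the hindered methine) followed by enolate hydroxylation with the N-sulfonyloxaziridine and silylation should give the protected acyloin that survives the next two oxidative steps.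

Step 7
Reactants: 12 ethyl 2-methyl-5-[(1S,6R)-6-methylcyclohex-2-en-1-yl]-4-oxo-3-[(triethylsilyl)oxy]hexanoate
Product: 13 ethyl 2-methyl-5-[(1S,6R)-6-methyl-4-oxocyclohex-2-en-1-yl]-4-oxo-3-[(triethylsilyl)oxy]hexanoate
Conditions: CrO3, 3,5-dimethylpyrazole, CH2Cl2, −20 °C
Reagents that add atoms: chromium trioxide O=[Cr](=O)=O
Why: allylic oxidation with the chromium trioxide–pyrazole complex should attack the ring methylene remote from the branched carbon and give the conjugated enone (the C9 carbonyl).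

Step 8
Reactants: 13 ethyl 2-methyl-5-[(1S,6R)-6-methyl-4-oxocyclohex-2-en-1-yl]-4-oxo-3-[(triethylsilyl)oxy]hexanoate
Product: 15 ethyl 5-[(1R,6R)-3-bromo-6-methyl-4-oxocyclohex-2-en-1-yl]-2-methyl-4-oxo-3-[(triethylsilyl)oxy]hexanoate, via dibromo ketone 14 (not isolated)
Conditions: Br2, CH2Cl2, 0 °C; then Et3N
Reagents that add atoms: bromine BrBr
Why: bromine addition to the enone and dehydrobromination should give the 2-bromo-enone, so that the enone α-carbon becomes an electrophile after conjugate addition.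

Step 9
Reactants: 15 ethyl 5-[(1R,6R)-3-bromo-6-methyl-4-oxocyclohex-2-en-1-yl]-2-methyl-4-oxo-3-[(triethylsilyl)oxy]hexanoate
Product: 17 ethyl 5-[(1R,6R)-3-bromo-6-methyl-4-oxocyclohex-2-en-1-yl]-2-methyl-3,4-dioxohexanoate, via acyloin 16 (not isolated)
Conditions: CrO3, H2SO4, H2O, acetone, 0 °C
Reagents that add atoms: none
Why: acidic hexavalent chromium should cleave the silyl ether and oxidise the acyloin to the 1,2-dione (chromic acid oxidation of a secondary alcohol).

Step 10
Reactants: 17 ethyl 5-[(1R,6R)-3-bromo-6-methyl-4-oxocyclohex-2-en-1-yl]-2-methyl-3,4-dioxohexanoate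
Product: 19 ethyl (1S,2R,6S,7R,10R)-2,5,10-trimethyl-3,4,8-trioxotricyclo[4.4.0.0(2,7)]decane-5-carboxylate, via Michael adduct 18 (not isolated)
Conditions: Cs2CO3, MeCN (high dilution), 0 °C → rt
Reagents that add atoms: none
Why: Proposed new method: the carbonate deprotonates the chain carbon flanked by ester and dione, this enolate adds to the β-carbon of the bromo-enone (6-exo-trig, reversible) to close the cyclohexane-1,2-dione ring (C5–C6 of 19, C6–C7 of the target), and the enolate of the second dione α-carbon then displaces bromide at the former enone α-carbon (4-exo-tet, irreversible) to close the cyclobutane (C2–C7 of 19, C2–C8 of the target). The closest known reaction types are the Michael-initiated ring closure of 2-halo-enones with dicarbonyl compounds and the intramolecular ketone-enolate alkylation that gives bicyclo[3.1.1]heptanones; they have not been combined on two different carbons of one tethered 1,2-dione. C6 of 19 is set by the tether, which delivers the nucleophile to the face carrying the chain, and C2 and C7 can only be joined in the bridged cis geometry, so a trans-fused adduct cannot close and should return by retro-Michael addition; C5 forms as a mixture that step 11 erases. The step needs C- over O-alkylation, which the substrate secures because O-alkylation would put an enol-ether double bond at a bridgehead of a bicyclo[2.2.2]octene. It also needs each nucleophilic carbon to carry one hydrogen only, which excludes the cyclopropane and dihydrofuran products usual for 2-bromo-enones. The competing 3-exo-trig attack of the hindered methine carbanion is uphill and reversible.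

Step 11
Reactants: 19 ethyl (1S,2R,6S,7R,10R)-2,5,10-trimethyl-3,4,8-trioxotricyclo[4.4.0.0(2,7)]decane-5-carboxylate
Product: 20 (1S,2R,6R,7R,10R)-2,5,10-trimethyltricyclo[4.4.0.0(2,7)]decane-3,4,8-trione
Conditions: LiCl, DMSO, H2O, 140 °C
Reagents that add atoms: none
Why: Krapcho dealkoxycarbonylation of the quaternary β-keto ester should remove the activating group under neutral conditions and leave one enolisable C5–H.

Step 12
Reactants: 20 (1S,2R,6R,7R,10R)-2,5,10-trimethyltricyclo[4.4.0.0(2,7)]decane-3,4,8-trione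
Product: 21 (1S,2R,5S,6S,7R,10R)-5-(hydroxymethyl)-2,5,10-trimethyltricyclo[4.4.0.0(2,7)]decane-3,4,8-trione
Conditions: 37% aq. CH2O, Et3N (cat.), THF, 0 °C
Reagents that add atoms: formaldehyde C=O
Why: base-catalysed aldol addition at the only enolisable α-carbon of the dione should take formaldehyde on the enolate face away from the C10 methyl side (the side of the flat C8 carbonyl), setting the quaternary centre (C6 of the target).

Step 13
Reactants: 21 (1S,2R,5S,6S,7R,10R)-5-(hydroxymethyl)-2,5,10-trimethyltricyclo[4.4.0.0(2,7)]decane-3,4,8-trione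
Product: 23 (1S,2R,6S,7S,8R,11R)-6-(hydroxymethyl)-2,6,11-trimethyltricyclo[5.4.0.0(2,8)]undecane-3,5,9-trione, via methyl enol ether 22 (not isolated)
Conditions: CH2N2 (excess), Et2O/MeOH, 0 °C; then 1 M HCl, THF, rt
Reagents that add atoms: diazomethane C=[N+]=[N-]; water O
Why: diazomethane homologation of the cyclic 1,2-dione, which has no enolisable α-hydrogen left, with acyl migration should insert CH2 between the two carbonyls (one-carbon ring expansion), and acid hydrolyses the enol ether formed by the excess reagent.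

Step 14
Reactants: 23 (1S,2R,6S,7S,8R,11R)-6-(hydroxymethyl)-2,6,11-trimethyltricyclo[5.4.0.0(2,8)]undecane-3,5,9-trione
Product: 24 (1S,2R,3R,5R,6S,7S,8R,11R)-3,5-dihydroxy-6-(hydroxymethyl)-2,6,11-trimethyltricyclo[5.4.0.0(2,8)]undecan-9-one
Conditions: Me4NBH(OAc)3, MeCN/AcOH, −30 → 0 °C
Reagents that add atoms: none
Why: Evans–Saksena hydroxyl-directed reduction should deliver hydride from the CH2OH side to C5 and then from the new C5 alkoxyborohydride to C3 (trans-1,3-diol), while the C9 ketone has no β-hydroxyl to direct its reduction.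

Step 15
Reactants: 24 (1S,2R,3R,5R,6S,7S,8R,11R)-3,5-dihydroxy-6-(hydroxymethyl)-2,6,11-trimethyltricyclo[5.4.0.0(2,8)]undecan-9-one
Product: 25 (1S,2R,3R,5R,6S,7S,8R,11R)-6-{[(tert-butyldimethylsilyl)oxy]methyl}-3,5-dihydroxy-2,6,11-trimethyltricyclo[5.4.0.0(2,8)]undecan-9-one
Conditions: TBSCl, imidazole, DMF, 0 °C
Reagents that add atoms: tert-butylchlorodimethylsilane CC(C)(C)[Si](C)(C)Cl
Why: the primary hydroxyl should be silylated selectively over the two secondary hydroxyls that flank quaternary carbons.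

Step 16
Reactants: 25 (1S,2R,3R,5R,6S,7S,8R,11R)-6-{[(tert-butyldimethylsilyl)oxy]methyl}-3,5-dihydroxy-2,6,11-trimethyltricyclo[5.4.0.0(2,8)]undecan-9-one; 26 (Z)-2-methylbut-2-enoic acid (angelic acid)
Product: 28 (1S,2R,3R,5R,6S,7S,8R,11R)-6-{[(tert-butyldimethylsilyl)oxy]methyl}-2,6,11-trimethyl-9-oxotricyclo[5.4.0.0(2,8)]undecane-3,5-diyl bis[(Z)-2-methylbut-2-enoate], via mixed anhydride 27 (not isolated)
Conditions: 26 (excess, at least 2 equiv), 2,4,6-trichlorobenzoyl chloride, Et3N, toluene, rt; then 25, 80 °C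
Reagents that add atoms: angelic acid (second equivalent of 26) C/C=C(/C)C(=O)O
Why: Yamaguchi-type acylation through the mixed anhydride, run without a nucleophilic catalyst and with two equivalents of the anhydride consumed, should esterify both hindered hydroxyls with retention of the Z geometry.

Step 17
Reactants: 28 (1S,2R,3R,5R,6S,7S,8R,11R)-6-{[(tert-butyldimethylsilyl)oxy]methyl}-2,6,11-trimethyl-9-oxotricyclo[5.4.0.0(2,8)]undecane-3,5-diyl bis[(Z)-2-methylbut-2-enoate]
Product: 29 (1S,2R,3R,5R,6S,7S,8R,11R)-6-(hydroxymethyl)-2,6,11-trimethyl-9-oxotricyclo[5.4.0.0(2,8)]undecane-3,5-diyl bis[(Z)-2-methylbut-2-enoate]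
Conditions: HF·pyridine, pyridine, THF, 0 °C → rt
Reagents that add atoms: none
Why: buffered fluoride desilylation should free the primary alcohol without acyl migration or Z/E isomerisation of the esters.

Compound list
1 | 4-methylcyclohexanone | CC1CCC(=O)CC1 | starting material
2 | (R)-trimethyl[(4-methylcyclohex-1-en-1-yl)oxy]silane | C[Si](C)(C)OC1=CC[C@H](C)CC1 | intermediate
3 | (R)-4-methylcyclohex-2-en-1-one | O=C1C=C[C@H](C)CC1 | intermediate
4 | (1R,4R)-4-methylcyclohex-2-en-1-ol (trans) | O[C@H]1C=C[C@H](C)CC1 | intermediate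
5 | methyl 2-methyl-3-oxobutanoate | COC(=O)C(C)C(C)=O | starting material
6 | (1R,4R)-4-methylcyclohex-2-en-1-yl 2-methyl-3-oxobutanoate | CC(=O)C(C)C(=O)O[C@H]1C=C[C@H](C)CC1 | intermediate
7 | 2-methyl-2-[(1S,6R)-6-methylcyclohex-2-en-1-yl]-3-oxobutanoic acid | CC(=O)C(C)(C(=O)O)[C@@H]1C=CCC[C@H]1C | intermediate
8 | 3-[(1S,6R)-6-methylcyclohex-2-en-1-yl]butan-2-one | CC(=O)C(C)[C@@H]1C=CCC[C@H]1C | intermediate
9 | ethyl (2S)-2-{[(trifluoromethyl)sulfonyl]oxy}propanoate | CCOC(=O)[C@H](C)OS(=O)(=O)C(F)(F)F | starting material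
10 | ethyl 2-methyl-5-[(1S,6R)-6-methylcyclohex-2-en-1-yl]-4-oxohexanoate | CCOC(=O)C(C)CC(=O)C(C)[C@@H]1C=CCC[C@H]1C | intermediate
11 | ethyl 3-hydroxy-2-methyl-5-[(1S,6R)-6-methylcyclohex-2-en-1-yl]-4-oxohexanoate | CCOC(=O)C(C)C(O)C(=O)C(C)[C@@H]1C=CCC[C@H]1C | intermediate
12 | ethyl 2-methyl-5-[(1S,6R)-6-methylcyclohex-2-en-1-yl]-4-oxo-3-[(triethylsilyl)oxy]hexanoate | CCOC(=O)C(C)C(O[Si](CC)(CC)CC)C(=O)C(C)[C@@H]1C=CCC[C@H]1C | intermediate
13 | ethyl 2-methyl-5-[(1S,6R)-6-methyl-4-oxocyclohex-2-en-1-yl]-4-oxo-3-[(triethylsilyl)oxy]hexanoate | CCOC(=O)C(C)C(O[Si](CC)(CC)CC)C(=O)C(C)[C@@H]1C=CC(=O)C[C@H]1C | intermediate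
14 | ethyl 5-(2,3-dibromo-6-methyl-4-oxocyclohexyl)-2-methyl-4-oxo-3-[(triethylsilyl)oxy]hexanoate (ring C1 and C6 as in 13) | CCOC(=O)C(C)C(O[Si](CC)(CC)CC)C(=O)C(C)[C@@H]1C(Br)C(Br)C(=O)C[C@H]1C | intermediate
15 | ethyl 5-[(1R,6R)-3-bromo-6-methyl-4-oxocyclohex-2-en-1-yl]-2-methyl-4-oxo-3-[(triethylsilyl)oxy]hexanoate | CCOC(=O)C(C)C(O[Si](CC)(CC)CC)C(=O)C(C)[C@@H]1C=C(Br)C(=O)C[C@H]1C | intermediate
16 | ethyl 5-[(1R,6R)-3-bromo-6-methyl-4-oxocyclohex-2-en-1-yl]-3-hydroxy-2-methyl-4-oxohexanoate | CCOC(=O)C(C)C(O)C(=O)C(C)[C@@H]1C=C(Br)C(=O)C[C@H]1C | intermediate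
17 | ethyl 5-[(1R,6R)-3-bromo-6-methyl-4-oxocyclohex-2-en-1-yl]-2-methyl-3,4-dioxohexanoate | CCOC(=O)C(C)C(=O)C(=O)C(C)[C@@H]1C=C(Br)C(=O)C[C@H]1C | intermediate
18 | ethyl (4aR,5R,8aR)-8-bromo-1,4,5-trimethyl-2,3,7-trioxodecahydronaphthalene-1-carboxylate (cis-fused; mixture at C1/C4/C8) | O=C1C(=O)C(C)[C@@H]2[C@@H](C(Br)C(=O)C[C@H]2C)C1(C)C(=O)OCC | intermediate
19 | ethyl (1S,2R,6S,7R,10R)-2,5,10-trimethyl-3,4,8-trioxotricyclo[4.4.0.0(2,7)]decane-5-carboxylate (C5 epimers) | O=C1C(=O)[C@]2(C)[C@@H]3[C@@H]([C@H]2C(=O)C[C@H]3C)C1(C)C(=O)OCC | intermediate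
20 | (1S,2R,6R,7R,10R)-2,5,10-trimethyltricyclo[4.4.0.0(2,7)]decane-3,4,8-trione (C5 epimers) | O=C1C(=O)[C@]2(C)[C@@H]3[C@@H]([C@H]2C(=O)C[C@H]3C)C1C | intermediate
21 | (1S,2R,5S,6S,7R,10R)-5-(hydroxymethyl)-2,5,10-trimethyltricyclo[4.4.0.0(2,7)]decane-3,4,8-trione | O=C1C(=O)[C@]2(C)[C@@H]3[C@@H]([C@H]2C(=O)C[C@H]3C)[C@@]1(C)CO | intermediate
22 | 6-(hydroxymethyl)-5-methoxy-2,6,11-trimethyltricyclo[5.4.0.0(2,8)]undec-4-ene-3,9-dione (one of two regioisomeric enol ethers; ring centres as in 23) | COC1=CC(=O)[C@]2(C)[C@@H]3[C@@H]([C@H]2C(=O)C[C@H]3C)[C@@]1(C)CO | intermediate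
23 | (1S,2R,6S,7S,8R,11R)-6-(hydroxymethyl)-2,6,11-trimethyltricyclo[5.4.0.0(2,8)]undecane-3,5,9-trione | O=C1CC(=O)[C@]2(C)[C@@H]3[C@@H]([C@H]2C(=O)C[C@H]3C)[C@@]1(C)CO | intermediate
24 | (1S,2R,3R,5R,6S,7S,8R,11R)-3,5-dihydroxy-6-(hydroxymethyl)-2,6,11-trimethyltricyclo[5.4.0.0(2,8)]undecan-9-one | O[C@@H]1C[C@@H](O)[C@]2(C)[C@@H]3[C@@H]([C@H]2C(=O)C[C@H]3C)[C@@]1(C)CO | intermediate
25 | (1S,2R,3R,5R,6S,7S,8R,11R)-6-{[(tert-butyldimethylsilyl)oxy]methyl}-3,5-dihydroxy-2,6,11-trimethyltricyclo[5.4.0.0(2,8)]undecan-9-one | O[C@@H]1C[C@@H](O)[C@]2(C)[C@@H]3[C@@H]([C@H]2C(=O)C[C@H]3C)[C@@]1(C)CO[Si](C)(C)C(C)(C)C | intermediate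
26 | (Z)-2-methylbut-2-enoic acid (angelic acid) | C/C=C(/C)C(=O)O | starting material
27 | (Z)-2-methylbut-2-enoic 2,4,6-trichlorobenzoic anhydride | C/C=C(/C)C(=O)OC(=O)c1c(Cl)cc(Cl)cc1Cl | intermediate
28 | (1S,2R,3R,5R,6S,7S,8R,11R)-6-{[(tert-butyldimethylsilyl)oxy]methyl}-2,6,11-trimethyl-9-oxotricyclo[5.4.0.0(2,8)]undecane-3,5-diyl bis[(Z)-2-methylbut-2-enoate] | C/C=C(/C)C(=O)O[C@@H]1C[C@@H](OC(=O)/C(C)=C\C)[C@]2(C)[C@@H]3[C@@H]([C@H]2C(=O)C[C@H]3C)[C@@]1(C)CO[Si](C)(C)C(C)(C)C | intermediate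
29 | (1S,2R,3R,5R,6S,7S,8R,11R)-6-(hydroxymethyl)-2,6,11-trimethyl-9-oxotricyclo[5.4.0.0(2,8)]undecane-3,5-diyl bis[(Z)-2-methylbut-2-enoate] | C/C=C(/C)C(=O)O[C@@H]1C[C@@H](OC(=O)/C(C)=C\C)[C@]2(C)[C@@H]3[C@@H]([C@H]2C(=O)C[C@H]3C)[C@@]1(C)CO | target

Total step count: 17. Longest linear sequence: 17 steps (from 1; 5, 9 and 26 are commercial partners).

Steps most likely to fail

Step 10 (the proposed method). After the conjugate addition, closure of the four-membered ring may be slower than ring contraction of the bromo ketone by the other ring enolate or than loss of HBr. The fallback separates the two bond formations and sets out from 17. Amine-catalysed conjugate addition (Et3N cat., CH2Cl2, −20 °C) should give the cis-fused bromo triketone 18 as an isolated compound. Finkelstein exchange (NaI, acetone) gives ethyl (4aR,5R,8aR)-8-iodo-1,4,5-trimethyl-2,3,7-trioxodecahydronaphthalene-1-carboxylate F1. The cyclobutane is then closed as a discrete intramolecular ketone-enolate alkylation (KOtBu, tBuOH/THF, 0 °C), the established way to bicyclo[3.1.1]heptanones, which returns to 19.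

Step 13. The diazomethane adduct may collapse to an epoxide, the quaternary carbon may migrate in place of the acyl group, or the reagent may attack the C8 ketone. The fallback sets out from 21. Lewis-acid-promoted homologation with ethyl diazoacetate (BF3·OEt2, CH2Cl2, −78 °C), where acyl migration leads to a stabilised 2-acyl-1,3-dione, should give ethyl (1S,2R,6S,7S,8R,11R)-6-(hydroxymethyl)-2,6,11-trimethyl-3,5,9-trioxotricyclo[5.4.0.0(2,8)]undecane-4-carboxylate F2. Krapcho dealkoxycarbonylation (LiCl, wet DMSO, 130 °C) then returns to 23.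

Step 16. Acylation of the two hindered secondary hydroxyls may stop at the mono-ester, and the activated angeloyl unit may isomerise to the E geometry under the forcing conditions. The fallback sets out from 25. Carbodiimide esterification (DCC, DMAP, CH2Cl2) with 2-(diphenoxyphosphoryl)propanoic acid gives (1S,2R,3R,5R,6S,7S,8R,11R)-6-{[(tert-butyldimethylsilyl)oxy]methyl}-2,6,11-trimethyl-9-oxotricyclo[5.4.0.0(2,8)]undecane-3,5-diyl bis[2-(diphenoxyphosphoryl)propanoate] F3. A Z-selective Horner–Wadsworth–Emmons olefination with acetaldehyde (NaI, DBU, THF, −78 → 0 °C) then builds both (Z)-2-methylbut-2-enoates after the hindered ester bonds exist, and returns to 28.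

Further compounds
F1 | step 10 | ethyl (4aR,5R,8aR)-8-iodo-1,4,5-trimethyl-2,3,7-trioxodecahydronaphthalene-1-carboxylate | O=C1C(=O)C(C)[C@@H]2[C@@H](C(I)C(=O)C[C@H]2C)C1(C)C(=O)OCC
F2 | step 13 | ethyl (1S,2R,6S,7S,8R,11R)-6-(hydroxymethyl)-2,6,11-trimethyl-3,5,9-trioxotricyclo[5.4.0.0(2,8)]undecane-4-carboxylate | CCOC(=O)C1C(=O)[C@]2(C)[C@@H]3[C@@H]([C@H]2C(=O)C[C@H]3C)[C@@](C)(CO)C1=O
F3 | step 16 | (1S,2R,3R,5R,6S,7S,8R,11R)-6-{[(tert-butyldimethylsilyl)oxy]methyl}-2,6,11-trimethyl-9-oxotricyclo[5.4.0.0(2,8)]undecane-3,5-diyl bis[2-(diphenoxyphosphoryl)propanoate] | CC(P(=O)(Oc1ccccc1)Oc1ccccc1)C(=O)O[C@@H]1C[C@@H](OC(=O)C(C)P(=O)(Oc2ccccc2)Oc2ccccc2)[C@]2(C)[C@@H]3[C@@H]([C@H]2C(=O)C[C@H]3C)[C@@]1(C)CO[Si](C)(C)C(C)(C)C
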